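The leftover was where I began: the part of the charge not standing as ring at 20.0 min was 68.6% in cedar and grew to 75.8% in maple, which had the larger charge.

all flasks: gas 3.8 mM (held)
- cedar: starting material 0.0085 M; run made earlier
- maple: starting material 0.013 M; run made earlier
- flask: starting material 0.017 M; time 20 min

- cedar (time / min: ring / %): 3.00: 4.8; 6.00: 13.5; 8.00: 18.1; 12.0: 25.5; 15.0: 26.8; 20.0: 31.4
- maple (time / min: ring / %): 1.50: 1.6; 2.50: 3.2; 4.00: 5.3; 6.00: 8.9; 8.00: 12.9; 12.0: 18.2; 20.0: 24.2

(standard deviation of a reading: 0.5 percentage points)

- at the start none of the gas is in solution

1. the ring standing at 20 min, as a percentage of the starting material charged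
2. the change that raises the amount of ring at 20 min, in percent of the starting material charged most ("none" if none brings more than 2 percentage points) (epsilon / zeta / none)
3. amount of ring at 20 min, in percent of the starting material charged, after epsilon

So I needed two amounts, the ring fraction and that leftover, and I multiplied their ratio, the odds of ring (a selectivity factor), by the charge:

cedar: 8.5 mM × 0.458 = 3.89 mM

maple: 13 mM × 0.319 = 4.15 mM

These products lay closer together than the charges did, so I took their mean, 4.02 mM, as the balance charge, the charge times ring over leftover. For the flask at 17 mM this gave:

ring fraction = balance charge / (balance charge + charge) = 19.1%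

- epsilon: doubling the saturation concentration of gas, all else as stated
- zeta: doubling the transfer coefficient of the gas, all else as stated

Both runs held the gas at 3.8 mM, so the balance charge gave me no reading on epsilon, the doubling of the gas's saturation concentration, or on zeta, the doubling of its transfer coefficient. The forecast gave 20.3%, above my 19.1%, with epsilon best at 33%, reasoning “If the rate is about first order in gas, ring rises substantially”.

The flask gave 19.7%; epsilon added 4.1 percentage points to reach 23.8%, and zeta added 0.71 points.

    starting material + activated form → open dimer (k = 2.50 M⁻¹ s⁻¹)
    starting material + activator → activated form (k = 0.830 M⁻¹ s⁻¹)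
    gas ⇌ activator, rate k3*(csat - [activator]) (kL = 0.0180 s⁻¹)
    activated form → ring (k = 0.00630 s⁻¹)
    starting material + activated form → side product (k = 0.100 M⁻¹ s⁻¹)

The flask's own balance charge came to 4.17 mM. For the neighbour flask, charged with 43.0 mM, the balance charge from cedar and maple gave a ring fraction of 8.55%. At 20.0 min that neighbour flask held open dimer at 85.1% and ring at 9.15%, so its own balance charge was 4.33 mM.

(The readings stem from a simulated flask on assumed constants.)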